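**Retrosynthetic overview**
- C8–Br is installed last, by invertive bromination of the endo allylic alcohol. Ring A (the Z enol ether) is closed second, by 5-exo-dig cycloisomerisation of a C10-hydroxy C6≡C7 alkyne.
- The skipped (Z)-enyne comes from copper-catalysed coupling of the C6 terminal alkyne with a (Z)-C1–C5 allylic bromide. The alkyne comes from one-carbon homologation of a lactol.
- The C8 oxygen comes from lactone enolate hydroxylation followed by triflate inversion. C13–Br comes from invertive bromination of the C13 alcohol.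
- Ring B is closed first, together with a temporary lactone, by palladium-catalysed oxycarbonylation of a syn-1-ene-3,5-diol; this sets C9.
- The diol comes from a chelation-controlled Mukaiyama aldol (C12) and a 1,3-syn reduction (C10) on (R)-2-(benzyloxy)butanal. C13 is set first, by ketoreductase reduction of ethyl 2-oxobutanoate.

Assumption: atom labels C1–C15 follow the target chain (C1 = alkyne CH, C7 = enol-ether carbon, C15 = CH3), and "exo" means the convex face of the cis-fused bicycle.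

The route is a paper design; it has not been run, and no synthesis of this compound is known to me.

**Route**

Step 1
Reactants: 1 ethyl 2-oxobutanoate
Product: 2 ethyl (2R)-2-hydroxybutanoate
Conditions: (R)-selective ketoreductase (NADPH-dependent), NADP+ (cat.), i-PrOH, KH2PO4/K2HPO4 buffer pH 7, 30 °C
Reagents that add atoms: none
Why: Enzymatic asymmetric ketone reduction; the ketoreductase delivers hydride from NADPH (recycled by isopropanol) to one face of the α-keto ester and sets the first stereocentre (C13, R).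

Step 2
Reactants: 2 ethyl (2R)-2-hydroxybutanoate
Product: 3 ethyl (2R)-2-(benzyloxy)butanoate
Conditions: BnOC(=NH)CCl3, TfOH (5 mol%), cyclohexane/CH2Cl2, rt
Reagents that add atoms: benzyl 2,2,2-trichloroacetimidate, N=C(OCc1ccccc1)C(Cl)(Cl)Cl
Why: Acid-catalysed imidate O-benzylation avoids base, so the α-stereocentre is not racemised.

Step 3
Reactants: 3 ethyl (2R)-2-(benzyloxy)butanoate
Product: 4 (2R)-2-(benzyloxy)butanal
Conditions: i-Bu2AlH (1.1 equiv), CH2Cl2, −78 °C; aq. KNaC4H4O6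
Reagents that add atoms: none
Why: Partial hydride reduction of an α-alkoxy ester stops at the chelated hemiacetal, which gives the aldehyde on work-up; it is used crude to keep C13 intact.

Step 4
Reactants: 4 (2R)-2-(benzyloxy)butanal, 5 2-(trimethylsilyloxy)buta-1,3-diene
Product: 7 (5R,6R)-6-(benzyloxy)-5-hydroxyoct-1-en-3-one, via O-trimethylsilyl aldol adduct 6 (not isolated)
Conditions: MgBr2·OEt2 (2.5 equiv), CH2Cl2, −78 → −20 °C; then 1 M HCl, THF, 0 °C
Reagents that add atoms: none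
Why: Chelation-controlled Mukaiyama aldol; the enol silane attacks the Mg-chelated α-benzyloxy aldehyde anti to the ethyl group and gives the 12,13-syn adduct (C12, R).

Step 5
Reactants: 7 (5R,6R)-6-(benzyloxy)-5-hydroxyoct-1-en-3-one
Product: 9 (3S,5R,6R)-6-(benzyloxy)oct-1-ene-3,5-diol, via diethylboron chelate 8 (not isolated)
Conditions: Et2BOMe (1.1 equiv), THF/MeOH 4:1, −78 °C; NaBH4; AcOH, MeOH co-evaporation
Reagents that add atoms: none
Why: Narasaka–Prasad reduction; external hydride attacks the six-membered boron chelate axially at −78 °C (1,2-reduction) and gives the 1,3-syn diol (C10, S).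

Step 6
Reactants: 9 (3S,5R,6R)-6-(benzyloxy)oct-1-ene-3,5-diol
Product: 10 (3aS,5R,6aS)-5-[(1R)-1-(benzyloxy)propyl]tetrahydrofuro[3,2-b]furan-2(3H)-one
Conditions: PdCl2 (10 mol%), CuCl2 (3 equiv), NaOAc (3 equiv), CO (1 atm), AcOH, rt
Reagents that add atoms: carbon monoxide, [C-]#[O+]
Why: Divalent-palladium oxycarbonylation (5-exo alkoxypalladation by C12–OH, CO insertion, lactonisation by C10–OH); only the cis-fused lactone can close, which fixes C9 and places the side chain exo (ring B 2,5-trans).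

Step 7
Reactants: 10 (3aS,5R,6aS)-5-[(1R)-1-(benzyloxy)propyl]tetrahydrofuro[3,2-b]furan-2(3H)-one
Product: 12 (3S,3aS,5R,6aS)-5-[(1R)-1-(benzyloxy)propyl]-3-hydroxytetrahydrofuro[3,2-b]furan-2(3H)-one, via potassium enolate 11 (not isolated)
Conditions: KN(SiMe3)2 (1.1 equiv), THF, −78 °C; 3-phenyl-2-(phenylsulfonyl)oxaziridine (racemic), −78 °C; AcOH
Reagents that add atoms: 3-phenyl-2-(phenylsulfonyl)oxaziridine, O=S(=O)(c1ccccc1)N1OC1c1ccccc1
Why: Davis enolate hydroxylation; the oxidant approaches the convex face of the bicyclic enolate and gives the exo C8 alcohol, and the low temperature suppresses β-elimination.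

Step 8
Reactants: 12 exo hydroxy lactone
Product: 13 (3S,3aR,5R,6aS)-5-[(1R)-1-(benzyloxy)propyl]-2-oxohexahydrofuro[3,2-b]furan-3-yl trifluoromethanesulfonate
Conditions: Tf2O (1.3 equiv), pyridine, CH2Cl2, −30 °C
Reagents that add atoms: trifluoromethanesulfonic anhydride, O=S(=O)(OS(=O)(=O)C(F)(F)F)C(F)(F)F
Why: O-sulfonylation turns the exo hydroxyl into a leaving group that is activated by the adjacent lactone carbonyl.

Step 9
Reactants: 13 exo triflate
Product: 15 (3R,3aS,5R,6aS)-5-[(1R)-1-(benzyloxy)propyl]-3-hydroxytetrahydrofuro[3,2-b]furan-2(3H)-one, via endo trifluoroacetate 14 (not isolated)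
Conditions: CF3CO2Cs (3 equiv), 2-butanone, rt; then MeOH, rt
Reagents that add atoms: caesium trifluoroacetate, [Cs+].[O-]C(=O)C(F)(F)F
Why: SN2 displacement of an α-lactone triflate by carboxylate inverts C8 to the endo configuration, and the labile trifluoroacetate is cleaved by methanol.

Step 10
Reactants: 15 endo hydroxy lactone
Product: 16 (3R,3aR,5R,6aS)-5-[(1R)-1-(benzyloxy)propyl]-3-[(tert-butyldimethylsilyl)oxy]tetrahydrofuro[3,2-b]furan-2(3H)-one
Conditions: TBSOTf (1.3 equiv), 2,6-lutidine, CH2Cl2, −78 → 0 °C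
Reagents that add atoms: tert-butyldimethylsilyl trifluoromethanesulfonate, CC(C)(C)[Si](C)(C)OS(=O)(=O)C(F)(F)F
Why: Silylation of the hindered endo alcohol protects C8–OH through the reduction and homologation steps.

Step 11
Reactants: 16 benzyl ether lactone
Product: 17 (3R,3aR,5R,6aS)-3-[(tert-butyldimethylsilyl)oxy]-5-[(1R)-1-hydroxypropyl]tetrahydrofuro[3,2-b]furan-2(3H)-one
Conditions: H2 (1 atm), 10% Pd/C, EtOAc, rt
Reagents that add atoms: none
Why: Hydrogenolysis removes the benzyl ether while the molecule has no alkene, alkyne or halide.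

Step 12
Reactants: 17 C13 alcohol
Product: 18 (3R,3aR,5R,6aS)-5-[(1S)-1-bromopropyl]-3-[(tert-butyldimethylsilyl)oxy]tetrahydrofuro[3,2-b]furan-2(3H)-one
Conditions: CBr4 (3 equiv), (n-C8H17)3P (3 equiv), toluene, 70 °C
Reagents that add atoms: carbon tetrabromide, BrC(Br)(Br)Br
Why: Appel bromination; bromide displaces the alkoxyphosphonium by SN2 and inverts C13 (R alcohol to S bromide).

Step 13
Reactants: 18 bromo lactone
Product: 19 (3R,3aR,5R,6aS)-5-[(1S)-1-bromopropyl]-3-[(tert-butyldimethylsilyl)oxy]hexahydrofuro[3,2-b]furan-2-ol (anomeric mixture)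
Conditions: i-Bu2AlH (1.2 equiv), CH2Cl2, −78 °C
Reagents that add atoms: none
Why: Partial reduction of the lactone to the lactol; the secondary bromide and silyl ether are inert at −78 °C.

Step 14
Reactants: 19 lactol
Product: 20 (2R,3S,5R)-5-[(1S)-1-bromopropyl]-2-[(1S)-1-[(tert-butyldimethylsilyl)oxy]prop-2-yn-1-yl]oxolan-3-ol
Conditions: dimethyl (1-diazo-2-oxopropyl)phosphonate (2 equiv), K2CO3, MeOH, 0 °C → rt
Reagents that add atoms: dimethyl (1-diazo-2-oxopropyl)phosphonate, CC(=O)C(=[N+]=[N-])P(=O)(OC)OC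
Why: Ohira–Bestmann (Seyferth–Gilbert) homologation of the open hydroxy-aldehyde form gives the C6≡C7 terminal alkyne and frees C10–OH.

Step 15
Reactants: 21 ethyl (2Z)-3-iodoprop-2-enoate, 22 ethynyltri(propan-2-yl)silane
Product: 23 ethyl (2Z)-5-[tri(propan-2-yl)silyl]pent-2-en-4-ynoate
Conditions: PdCl2(PPh3)2 (2 mol%), CuI (4 mol%), Et3N, THF, 0 °C → rt
Reagents that add atoms: none
Why: Sonogashira coupling proceeds with retention of the Z vinyl iodide geometry.

Step 16
Reactants: 23 (Z)-enynoate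
Product: 24 (2Z)-5-[tri(propan-2-yl)silyl]pent-2-en-4-yn-1-ol
Conditions: i-Bu2AlH (2.2 equiv), CH2Cl2, −78 °C
Reagents that add atoms: none
Why: 1,2-Reduction of the conjugated ester gives the Z allylic alcohol without touching the enyne.

Step 17
Reactants: 24 (Z)-enynol
Product: 25 [(3Z)-5-bromopent-3-en-1-yn-1-yl]tri(propan-2-yl)silane
Conditions: CBr4, PPh3, CH2Cl2, 0 °C
Reagents that add atoms: carbon tetrabromide, BrC(Br)(Br)Br
Why: Appel bromination of a primary allylic alcohol at 0 °C keeps the Z geometry.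

Step 18
Reactants: 20 terminal alkyne, 25 (Z)-allylic bromide
Product: 26 (2R,3S,5R)-5-[(1S)-1-bromopropyl]-2-[(1S,5Z)-1-[(tert-butyldimethylsilyl)oxy]-8-[tri(propan-2-yl)silyl]oct-5-ene-2,7-diyn-1-yl]oxolan-3-ol
Conditions: CuI (20 mol%), K2CO3 (1.5 equiv), Bu4NCl (20 mol%), DMF, rt
Reagents that add atoms: none
Why: Copper-catalysed alkynyl–allyl coupling; the copper acetylide displaces the primary allylic bromide at the α-carbon and builds the skipped (Z)-enyne without strong base.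

Step 19
Reactants: 26 alkynol
Product: 27 (2Z,3R,3aR,5R,6aS)-5-[(1S)-1-bromopropyl]-3-[(tert-butyldimethylsilyl)oxy]-2-[(3Z)-6-[tri(propan-2-yl)silyl]hex-3-en-5-yn-1-ylidene]hexahydrofuro[3,2-b]furan
Conditions: AuCl (5 mol%), K2CO3 (10 mol%), MeCN, rt, dark
Reagents that add atoms: none
Why: Monovalent-gold 5-exo-dig hydroalkoxylation closes ring A; anti oxyauration followed by protodeauration gives the Z enol ether, and carbonate buffering prevents exo-to-endo isomerisation.

Step 20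
Reactants: 27 bis-silyl enol ether
Product: 28 (2Z,3R,3aS,5R,6aS)-5-[(1S)-1-bromopropyl]-2-[(3Z)-hex-3-en-5-yn-1-ylidene]hexahydrofuro[3,2-b]furan-3-ol
Conditions: Bu4NF (2.5 equiv), THF, 0 °C
Reagents that add atoms: none
Why: Fluoride desilylation removes the O-silyl and C-silyl groups in one operation; the enol ether is stable to base.

Step 21
Reactants: 28 endo allylic alcohol
Product: 29 (2Z,3S,3aR,5R,6aS)-3-bromo-5-[(1S)-1-bromopropyl]-2-[(3Z)-hex-3-en-5-yn-1-ylidene]hexahydrofuro[3,2-b]furan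
Conditions: CBr4 (1.5 equiv), PPh3 (1.5 equiv), 2,6-di-tert-butylpyridine, CH2Cl2, −20 → 0 °C
Reagents that add atoms: carbon tetrabromide, BrC(Br)(Br)Br
Why: Appel bromination; bromide attacks the activated allylic C8 from the open convex face (SN2), inverting the endo alcohol to the exo bromide (C8, S), with the hindered base protecting the enol ether.

**Compound list**

1 | ethyl 2-oxobutanoate | CCC(=O)C(=O)OCC | starting material
2 | ethyl (2R)-2-hydroxybutanoate | CC[C@@H](O)C(=O)OCC | intermediate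
3 | ethyl (2R)-2-(benzyloxy)butanoate | CC[C@@H](OCc1ccccc1)C(=O)OCC | intermediate
4 | (2R)-2-(benzyloxy)butanal | CC[C@@H](OCc1ccccc1)C=O | intermediate
5 | 2-(trimethylsilyloxy)buta-1,3-diene | C=CC(=C)O[Si](C)(C)C | starting material
6 | (5R,6R)-6-(benzyloxy)-5-(trimethylsilyloxy)oct-1-en-3-one (not isolated) | C=CC(=O)C[C@H]([C@H](OCc1ccccc1)CC)O[Si](C)(C)C | intermediate
7 | (5R,6R)-6-(benzyloxy)-5-hydroxyoct-1-en-3-one | C=CC(=O)C[C@H]([C@H](OCc1ccccc1)CC)O | intermediate
8 | diethylboron chelate (O-diethylboryl derivative) of 7 (not isolated) | C=CC(=O)C[C@H]([C@H](OCc1ccccc1)CC)OB(CC)CC | intermediate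
9 | (3S,5R,6R)-6-(benzyloxy)oct-1-ene-3,5-diol | C=C[C@@H](O)C[C@H]([C@H](OCc1ccccc1)CC)O | intermediate
10 | (3aS,5R,6aS)-5-[(1R)-1-(benzyloxy)propyl]tetrahydrofuro[3,2-b]furan-2(3H)-one (cis-fused, side chain exo) | O=C1O[C@H]2C[C@H]([C@H](OCc3ccccc3)CC)O[C@H]2C1 | intermediate
11 | potassium enolate of 10 (not isolated) | [K+].[O-]C1=C[C@@H]2O[C@@H]([C@H](OCc3ccccc3)CC)C[C@@H]2O1 | intermediate
12 | (3S,3aS,5R,6aS)-5-[(1R)-1-(benzyloxy)propyl]-3-hydroxytetrahydrofuro[3,2-b]furan-2(3H)-one (C8–OH exo) | O=C1O[C@H]2C[C@H]([C@H](OCc3ccccc3)CC)O[C@H]2[C@@H]1O | intermediate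
13 | (3S,3aR,5R,6aS)-5-[(1R)-1-(benzyloxy)propyl]-2-oxohexahydrofuro[3,2-b]furan-3-yl trifluoromethanesulfonate (exo) | O=C1O[C@H]2C[C@H]([C@H](OCc3ccccc3)CC)O[C@H]2[C@@H]1OS(=O)(=O)C(F)(F)F | intermediate
14 | (3R,3aR,5R,6aS)-5-[(1R)-1-(benzyloxy)propyl]-2-oxohexahydrofuro[3,2-b]furan-3-yl trifluoroacetate (endo, not isolated) | O=C1O[C@H]2C[C@H]([C@H](OCc3ccccc3)CC)O[C@H]2[C@H]1OC(=O)C(F)(F)F | intermediate
15 | (3R,3aS,5R,6aS)-5-[(1R)-1-(benzyloxy)propyl]-3-hydroxytetrahydrofuro[3,2-b]furan-2(3H)-one (C8–OH endo) | O=C1O[C@H]2C[C@H]([C@H](OCc3ccccc3)CC)O[C@H]2[C@H]1O | intermediate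
16 | (3R,3aR,5R,6aS)-5-[(1R)-1-(benzyloxy)propyl]-3-[(tert-butyldimethylsilyl)oxy]tetrahydrofuro[3,2-b]furan-2(3H)-one | O=C1O[C@H]2C[C@H]([C@H](OCc3ccccc3)CC)O[C@H]2[C@H]1O[Si](C)(C)C(C)(C)C | intermediate
17 | (3R,3aR,5R,6aS)-3-[(tert-butyldimethylsilyl)oxy]-5-[(1R)-1-hydroxypropyl]tetrahydrofuro[3,2-b]furan-2(3H)-one | O=C1O[C@H]2C[C@H]([C@H](O)CC)O[C@H]2[C@H]1O[Si](C)(C)C(C)(C)C | intermediate
18 | (3R,3aR,5R,6aS)-5-[(1S)-1-bromopropyl]-3-[(tert-butyldimethylsilyl)oxy]tetrahydrofuro[3,2-b]furan-2(3H)-one | O=C1O[C@H]2C[C@H]([C@@H](Br)CC)O[C@H]2[C@H]1O[Si](C)(C)C(C)(C)C | intermediate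
19 | (3R,3aR,5R,6aS)-5-[(1S)-1-bromopropyl]-3-[(tert-butyldimethylsilyl)oxy]hexahydrofuro[3,2-b]furan-2-ol (anomeric mixture) | OC1O[C@H]2C[C@H]([C@@H](Br)CC)O[C@H]2[C@H]1O[Si](C)(C)C(C)(C)C | intermediate
20 | (2R,3S,5R)-5-[(1S)-1-bromopropyl]-2-[(1S)-1-[(tert-butyldimethylsilyl)oxy]prop-2-yn-1-yl]oxolan-3-ol | C#C[C@H](O[Si](C)(C)C(C)(C)C)[C@@H]1O[C@@H]([C@@H](Br)CC)C[C@@H]1O | intermediate
21 | ethyl (2Z)-3-iodoprop-2-enoate | CCOC(=O)/C=C\I | starting material
22 | ethynyltri(propan-2-yl)silane | C#C[Si](C(C)C)(C(C)C)C(C)C | starting material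
23 | ethyl (2Z)-5-[tri(propan-2-yl)silyl]pent-2-en-4-ynoate | CCOC(=O)/C=C\C#C[Si](C(C)C)(C(C)C)C(C)C | intermediate
24 | (2Z)-5-[tri(propan-2-yl)silyl]pent-2-en-4-yn-1-ol | OC/C=C\C#C[Si](C(C)C)(C(C)C)C(C)C | intermediate
25 | [(3Z)-5-bromopent-3-en-1-yn-1-yl]tri(propan-2-yl)silane | BrC/C=C\C#C[Si](C(C)C)(C(C)C)C(C)C | intermediate
26 | (2R,3S,5R)-5-[(1S)-1-bromopropyl]-2-[(1S,5Z)-1-[(tert-butyldimethylsilyl)oxy]-8-[tri(propan-2-yl)silyl]oct-5-ene-2,7-diyn-1-yl]oxolan-3-ol | CC(C)[Si](C(C)C)(C(C)C)C#C/C=C\CC#C[C@H](O[Si](C)(C)C(C)(C)C)[C@@H]1O[C@@H]([C@@H](Br)CC)C[C@@H]1O | intermediate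
27 | (2Z,3R,3aR,5R,6aS)-5-[(1S)-1-bromopropyl]-3-[(tert-butyldimethylsilyl)oxy]-2-[(3Z)-6-[tri(propan-2-yl)silyl]hex-3-en-5-yn-1-ylidene]hexahydrofuro[3,2-b]furan | CC(C)[Si](C(C)C)(C(C)C)C#C/C=C\C/C=C1\O[C@H]2C[C@H]([C@@H](Br)CC)O[C@H]2[C@H]1O[Si](C)(C)C(C)(C)C | intermediate
28 | (2Z,3R,3aS,5R,6aS)-5-[(1S)-1-bromopropyl]-2-[(3Z)-hex-3-en-5-yn-1-ylidene]hexahydrofuro[3,2-b]furan-3-ol (C8–OH endo) | C#C/C=C\C/C=C1\O[C@H]2C[C@H]([C@@H](Br)CC)O[C@H]2[C@H]1O | intermediate
29 | (2Z,3S,3aR,5R,6aS)-3-bromo-5-[(1S)-1-bromopropyl]-2-[(3Z)-hex-3-en-5-yn-1-ylidene]hexahydrofuro[3,2-b]furan (CNP0105780.1) | C#C/C=C\C/C=C1\O[C@H]2C[C@H]([C@@H](Br)CC)O[C@H]2[C@@H]1Br | target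

**Step count**
Total: 21 steps. Longest linear sequence: 18 steps (steps 1–14 and 18–21); steps 15–17 make the side-chain bromide.

**Three steps most likely to fail**

Step 21. The substrate is a 2-alkoxyallylic alcohol; SN2′ attack at C6, ionisation, or acid-induced migration of the enol ether (towards a furan) can compete with direct displacement. The fallback sets out from 26 and comes back at 29; it puts the bromide on C8 before ring A exists. The C10 hydroxyl of 26 is protected with 4-methoxybenzyl trichloroacetimidate and cat. La(OTf)3 to give the C10 4-methoxybenzyl ether F1. Bu4NF removes both silyl groups to give the propargylic alcohol F2. CBr4/PPh3 inverts C8 to the propargylic bromide F3. DDQ in buffered CH2Cl2 frees C10–OH to give the hydroxy bromide F4. F4 is then cyclised with the silver-free cationic monovalent-gold catalyst [(2-biphenylyl)(t-Bu)2P]Au(NCMe)SbF6 in CH2Cl2, which gives 29 directly.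

Step 19. The propargylic oxygen could bias attack towards C6 (6-endo), and the skipped enyne or the exocyclic enol ether may not tolerate the catalyst. The fallback sets out from 26 and comes back at 27. Iodine-induced 5-exo cyclisation (I2, NaHCO3, MeCN, 0 °C) gives, by anti addition, the (E)-iodo enol ether F5. Zerovalent-palladium formate reduction (Pd(PPh3)4, HCO2H, Et3N, DMF, rt) replaces iodine by hydrogen with retention of geometry and gives 27.

Step 7. The lactone enolate carries a β-alkoxy leaving group (the ring B oxygen) and may open by elimination before it is oxidised. The fallback sets out from 10 and comes back at 12. Soft enolisation (TBSOTf, Et3N, CH2Cl2, 0 °C) gives the ketene silyl acetal F6 without a free metal enolate. Rubottom oxidation with dimethyldioxirane on the convex face, with silyl shift, gives the exo silyloxy lactone F7. HF·pyridine in THF then gives 12.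

Further compounds
F1 | step 21 | C10 4-methoxybenzyl ether of 26 | CC(C)[Si](C(C)C)(C(C)C)C#C/C=C\CC#C[C@H](O[Si](C)(C)C(C)(C)C)[C@@H]1O[C@@H]([C@@H](Br)CC)C[C@@H]1OCc1ccc(OC)cc1
F2 | step 21 | desilylated propargylic alcohol (C8–OH, C10–OPMB, terminal alkyne) | C#C/C=C\CC#C[C@H](O)[C@@H]1O[C@@H]([C@@H](Br)CC)C[C@@H]1OCc1ccc(OC)cc1
F3 | step 21 | C8 propargylic bromide (inverted, C10–OPMB) | C#C/C=C\CC#C[C@@H](Br)[C@@H]1O[C@@H]([C@@H](Br)CC)C[C@@H]1OCc1ccc(OC)cc1
F4 | step 21 | C8 propargylic bromide with free C10–OH | C#C/C=C\CC#C[C@@H](Br)[C@@H]1O[C@@H]([C@@H](Br)CC)C[C@@H]1O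
F5 | step 19 | (E)-C6-iodo enol ether analogue of 27 | CC(C)[Si](C(C)C)(C(C)C)C#C/C=C\C/C(I)=C1\O[C@H]2C[C@H]([C@@H](Br)CC)O[C@H]2[C@H]1O[Si](C)(C)C(C)(C)C
F6 | step 7 | tert-butyldimethylsilyl ketene acetal of 10 | CC(C)(C)[Si](C)(C)OC1=C[C@@H]2O[C@@H]([C@H](OCc3ccccc3)CC)C[C@@H]2O1
F7 | step 7 | exo C8 tert-butyldimethylsilyloxy lactone (silyl ether of 12) | O=C1O[C@H]2C[C@H]([C@H](OCc3ccccc3)CC)O[C@H]2[C@@H]1O[Si](C)(C)C(C)(C)C
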